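**Strategy.** The 1,2-dioxane (O1, O2, C3–C6) is disconnected at C4–C5 and O1–C6. C6 is quaternary and flanked by the CH2 C5, the signature of a 1,1-disubstituted alkene. C4 and C5 are both alpha to oxygenated carbons (C3, C6), a like-polarity pair, so C4 is raised to an aldehyde. A SnCl4-promoted Prins-type annulation then joins the aldehyde carbon to the CH2 terminus of a farnesyl-derived tetraene and lets the tert-butylperoxy oxygen on C3 trap the C6 cation, closing the ring in one operation. The precursor is an acyclic alpha-peroxy aldehyde made from (S)-malate; the extra C4 hydroxyl is removed by radical deoxygenation.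

Key step: step 5

Remark: the configuration at C4 of 9 and 10 is left open in name and SMILES, because both epimers converge on 11.

Step 1
Reactants: 1 (2E,6E)-farnesyl bromide; 2 2-methylallylmagnesium chloride (CH2=C(CH3)CH2MgCl)
Product: 3 (5E,9E)-2,6,10,14-tetramethylpentadeca-1,5,9,13-tetraene
Conditions: THF, −20 °C to rt
Reagents that add atoms: none
Why: Allyl–allyl cross-coupling, in which the symmetrical methallyl Grignard reagent should displace the primary allylic bromide by SN2 at the unhindered carbon and leave both E alkenes untouched; no stereocenter is formed.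

Step 2
Reactants: 4 dimethyl (S)-malate
Product: 5 dimethyl (2S,3R)-2-hydroxy-3-methylbutanedioate
Conditions: LiN(SiMe3)2 (2.2 equiv), THF, −78 to −20 °C; MeI, −78 °C to rt; aq NH4Cl
Reagents that add atoms: iodomethane, CI
Why: Fráter–Seebach alkylation, in which the chelated alkoxide enolate should be methylated anti to the alkoxide, so that the anti isomer is expected to predominate and the methyl-bearing carbon (C2 of the target) is set as R.

Step 3
Reactants: 5 dimethyl (2S,3R)-2-hydroxy-3-methylbutanedioate
Product: 7 dimethyl (2R,3R)-2-(tert-butylperoxy)-3-methylbutanedioate, via triflate 6 (not isolated)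
Conditions: Tf2O, 2,6-lutidine, CH2Cl2, −78 °C; then tBuOOK (3 equiv, from tBuOOH and KOtBu), THF, −78 to 0 °C
Reagents that add atoms: tert-butyl hydroperoxide, CC(C)(C)OO
Why: Alkylation of a hydroperoxide with an alkyl triflate, in which SN2 displacement of the alpha-triflyloxy ester by the weakly basic tert-butylperoxide anion should proceed with inversion and set the peroxide-bearing carbon (C3 of the target) in its final configuration.

Step 4
Reactants: 7 dimethyl (2R,3R)-2-(tert-butylperoxy)-3-methylbutanedioate
Product: 8 methyl (2R,3R)-3-(tert-butylperoxy)-2-methyl-4-oxobutanoate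
Conditions: iBu2AlH (1.05 equiv), CH2Cl2, −78 °C; MeOH, aq potassium sodium tartrate; used crude
Reagents that add atoms: none
Why: Partial reduction of an ester to an aldehyde, in which the alpha-peroxy ester is the more electrophilic and less hindered of the two and should give a chelated aluminate that holds until work-up, while dialkyl peroxides tolerate iBu2AlH at −78 °C and no stereocenter is touched.

Step 5
Reactants: 8 methyl (2R,3R)-3-(tert-butylperoxy)-2-methyl-4-oxobutanoate; 3 (5E,9E)-2,6,10,14-tetramethylpentadeca-1,5,9,13-tetraene (1.5 equiv)
Product: 9 methyl (2R)-2-[(3R,6R)-4-hydroxy-6-methyl-6-[(3E,7E)-4,8,12-trimethyltrideca-3,7,11-trien-1-yl]-1,2-dioxan-3-yl]propanoate (C4 epimers)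
Conditions: SnCl4 (1.1 equiv), 2,6-di-tert-butyl-4-methylpyridine, CH2Cl2, −78 °C; aq NaHCO3
Reagents that add atoms: none
Why: Proposed new method: SnCl4 chelates the aldehyde oxygen and the proximal peroxide oxygen of 8, the CH2 terminus of the 1,1-disubstituted alkene of 3 attacks the activated carbonyl carbon (Prins addition, forming C4–C5), and the resulting tertiary C6 cation is trapped by the distal peroxide oxygen O1 with loss of the tert-butyl group as 2-methylpropene (forming O1–C6). The closest known reaction types are the Prins and carbonyl-ene additions of Lewis acid-activated aldehydes to 1,1-disubstituted alkenes, the annulation of peroxycarbenium ions with alkenes in which a silyl peroxide oxygen traps the cation to give 1,2-dioxolanes, and the silver-induced dealkylative cyclisation of haloalkyl tert-butyl peroxides. The 1,2-dioxane closes by attack of O1 on the planar C6 cation, formally a 6-endo closure across the former C5=C6 alkene, through a chair transition state. C6 is controlled by 1,4-induction from C3, the C3 propanoate arm and the long C6 chain both sitting equatorial and the C6 methyl axial to give the 3,6-trans (6R) isomer, a preference expected to be only moderate so that the C6 epimer may have to be removed by chromatography; C4 is set by chelation control but is of no consequence because its hydroxyl is removed. The step needs chemoselectivity for the terminal alkene over the three trisubstituted ones and Markovnikov regioselectivity, both secured by the unhindered CH2 terminus that leads to a tertiary cation placed to form a six-membered ring with O1, while the hindered pyridine base suppresses proton-initiated polyene cyclisation.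

Step 6
Reactants: 9 methyl (2R)-2-[(3R,6R)-4-hydroxy-6-methyl-6-[(3E,7E)-4,8,12-trimethyltrideca-3,7,11-trien-1-yl]-1,2-dioxan-3-yl]propanoate
Product: 10 methyl (2R)-2-[(3R,6R)-4-(1H-imidazole-1-carbothioyloxy)-6-methyl-6-[(3E,7E)-4,8,12-trimethyltrideca-3,7,11-trien-1-yl]-1,2-dioxan-3-yl]propanoate (C4 epimers)
Conditions: 1,1'-thiocarbonyldiimidazole, DMAP (cat.), CH2Cl2, rt to 40 °C
Reagents that add atoms: 1,1'-thiocarbonyldiimidazole, S=C(n1ccnc1)n1ccnc1
Why: Thioacylation of the secondary alcohol under neutral conditions should give the thiocarbonyl derivative needed for Barton–McCombie deoxygenation without touching the peroxide, the ester or the alkenes; no stereocenter of the target is affected.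

Step 7
Reactants: 10 methyl (2R)-2-[(3R,6R)-4-(1H-imidazole-1-carbothioyloxy)-6-methyl-6-[(3E,7E)-4,8,12-trimethyltrideca-3,7,11-trien-1-yl]-1,2-dioxan-3-yl]propanoate
Product: 11 methyl (2R)-2-[(3S,6R)-6-methyl-6-[(3E,7E)-4,8,12-trimethyltrideca-3,7,11-trien-1-yl]-1,2-dioxan-3-yl]propanoate
Conditions: Bu3SnH, Et3B, air (trace), toluene, rt
Reagents that add atoms: none
Why: Barton–McCombie deoxygenation, in which the stannyl radical should add to the thiocarbonyl group far faster than to the O–O bond and the secondary C4 radical should take hydrogen from Bu3SnH before it can attack the ring peroxide, whose geometry disfavours intramolecular substitution; C3 and C6 are untouched and initiation at room temperature spares the peroxide.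

**Compound list**

1 | (2E,6E)-farnesyl bromide | BrC/C=C(\C)CC/C=C(\C)CCC=C(C)C | starting material
2 | 2-methylallylmagnesium chloride | CC(=C)C[Mg]Cl | starting material
3 | (5E,9E)-2,6,10,14-tetramethylpentadeca-1,5,9,13-tetraene | C=C(C)CC/C=C(\C)CC/C=C(\C)CCC=C(C)C | intermediate
4 | dimethyl (S)-malate | COC(=O)C[C@H](O)C(=O)OC | starting material
5 | dimethyl (2S,3R)-2-hydroxy-3-methylbutanedioate | COC(=O)[C@H](C)[C@H](O)C(=O)OC | intermediate
6 | dimethyl (2S,3R)-3-methyl-2-(trifluoromethylsulfonyloxy)butanedioate (triflate, not isolated) | COC(=O)[C@H](C)[C@H](OS(=O)(=O)C(F)(F)F)C(=O)OC | intermediate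
7 | dimethyl (2R,3R)-2-(tert-butylperoxy)-3-methylbutanedioate | COC(=O)[C@H](C)[C@@H](OOC(C)(C)C)C(=O)OC | intermediate
8 | methyl (2R,3R)-3-(tert-butylperoxy)-2-methyl-4-oxobutanoate | COC(=O)[C@H](C)[C@@H](OOC(C)(C)C)C=O | intermediate
9 | methyl (2R)-2-[(3R,6R)-4-hydroxy-6-methyl-6-[(3E,7E)-4,8,12-trimethyltrideca-3,7,11-trien-1-yl]-1,2-dioxan-3-yl]propanoate (C4 epimers) | COC(=O)[C@H](C)[C@@H]1C(O)C[C@@](C)(CC/C=C(\C)CC/C=C(\C)CCC=C(C)C)OO1 | intermediate
10 | methyl (2R)-2-[(3R,6R)-4-(1H-imidazole-1-carbothioyloxy)-6-methyl-6-[(3E,7E)-4,8,12-trimethyltrideca-3,7,11-trien-1-yl]-1,2-dioxan-3-yl]propanoate (C4 epimers) | COC(=O)[C@H](C)[C@@H]1C(OC(=S)n2ccnc2)C[C@@](C)(CC/C=C(\C)CC/C=C(\C)CCC=C(C)C)OO1 | intermediate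
11 | methyl (2R)-2-[(3S,6R)-6-methyl-6-[(3E,7E)-4,8,12-trimethyltrideca-3,7,11-trien-1-yl]-1,2-dioxan-3-yl]propanoate | COC(=O)[C@H](C)[C@@H]1CC[C@@](C)(CC/C=C(\C)CC/C=C(\C)CCC=C(C)C)OO1 | target

**Step count and risks**

Total step count: 7. Longest linear sequence: 6 steps (4 to 11, steps 2 to 7); step 1 is the convergent branch.

The three steps most likely to fail:

Step 5 (proposed new method). The C6 cation may lose a proton (ene pathway) or be captured by chloride before the hindered peroxide oxygen closes the ring. The Lewis acid may fragment the alpha-peroxy aldehyde, and the facial selectivity at C6 may be poor. The fallback separates the two bond formations and uses known reaction types. Setting out from 8 and 3, the addition is run as a chloride-terminated Prins reaction (TiCl4, CH2Cl2, −78 °C), which should give the open-chain tertiary chloride methyl (2R,3R,9E,13E)-3-(tert-butylperoxy)-6-chloro-4-hydroxy-2,6,10,14,18-pentamethylnonadeca-9,13,17-trienoate F1. This is isolated, and the ring is closed by silver-assisted ionisation (AgBF4, 2,6-di-tert-butylpyridine, CH2Cl2, −40 °C). The tert-butyl peroxide oxygen should capture the tertiary cation with loss of 2-methylpropene, as in the known dealkylative cyclisation of haloalkyl tert-butyl peroxides. The route is rejoined at 9.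

Step 4. Over-reduction to the alcohol, attack at the wrong ester, or epimerisation and base-induced fragmentation of the alpha-peroxy aldehyde during work-up may occur. The fallback replaces the partial reduction by full reduction and re-oxidation. Setting out from 7, NaBH4 in MeOH/THF at 0 °C should reduce only the activated alpha-peroxy ester to the primary alcohol methyl (2R,3R)-3-(tert-butylperoxy)-4-hydroxy-2-methylbutanoate F2. This stable alcohol is purified and oxidised with Dess–Martin periodinane (NaHCO3, CH2Cl2, 0 °C) immediately before use, and the route is rejoined at 8.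

Step 7. Stannyl radicals may attack the O–O bond, or the C4 radical may undergo beta-scission with ring opening. The fallback avoids a carbon radical altogether. Setting out from 9, dehydration with Ph2S[OC(CF3)2Ph]2 (Martin sulfurane; CH2Cl2, 0 °C), expected to eliminate toward C5 and away from the oxygen-bearing C3, should give methyl (2R)-2-[(3S,6R)-6-methyl-6-[(3E,7E)-4,8,12-trimethyltrideca-3,7,11-trien-1-yl]-3,6-dihydro-1,2-dioxin-3-yl]propanoate F3. Diimide (KO2CN=NCO2K, AcOH, MeOH, 0 °C) reduces the cis-disubstituted ring alkene faster than the trisubstituted chain alkenes and leaves O–O bonds intact, and the route is rejoined at 11.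

Further compounds
F1 | step 5 | methyl (2R,3R,9E,13E)-3-(tert-butylperoxy)-6-chloro-4-hydroxy-2,6,10,14,18-pentamethylnonadeca-9,13,17-trienoate (C4 and C6 epimers) | COC(=O)[C@H](C)[C@@H](OOC(C)(C)C)C(O)CC(C)(Cl)CC/C=C(\C)CC/C=C(\C)CCC=C(C)C
F2 | step 4 | methyl (2R,3R)-3-(tert-butylperoxy)-4-hydroxy-2-methylbutanoate | COC(=O)[C@H](C)[C@@H](OOC(C)(C)C)CO
F3 | step 7 | methyl (2R)-2-[(3S,6R)-6-methyl-6-[(3E,7E)-4,8,12-trimethyltrideca-3,7,11-trien-1-yl]-3,6-dihydro-1,2-dioxin-3-yl]propanoate | COC(=O)[C@H](C)[C@@H]1C=C[C@@](C)(CC/C=C(\C)CC/C=C(\C)CCC=C(C)C)OO1
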